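The charges of first end groups run from 0.080 M in midnight up to 1.2 M in noon, with gas held at 12 mM, and each flask has to be placed by its links.

in all of them: gas 12 mM (held)
- blue: first end groups 0.11 M; run made earlier
- grey: first end groups 1.7 M; run made earlier
- noon: first end groups 1.2 M; time 1.0 h
- spring: first end groups 0.10 M; time 1.0 h
- summer: first end groups 0.15 M; time 1.0 h
- midnight: first end groups 0.080 M; time 1.0 h
- winter: first end groups 0.30 M; time 1.0 h

| run | time / min | links / % | first end groups / % |
|---|---|---|---|
| blue | 3.00 | 28.0 | 68.8 |
| blue | 8.00 | 58.6 | 27.2 |
| blue | 20.0 | 64.8 | 9.5 |
| blue | 40.0 | 56.0 | 7.9 |
| grey | 3.00 | 0.8 | 95.4 |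
| grey | 8.00 | 1.4 | 86.8 |
| grey | 20.0 | 1.6 | 65.4 |
| grey | 40.0 | 2.7 | 32.5 |

(standard deviation of a reading: 0.3 percentage points)

- a species is counted by the first end groups in it: one side product counts as two
- at the start none of second end groups is dissolved
- steps that have been proposed: first end groups + second end groups <-> links + by-product; gas <-> second end groups; first end groups + links -> side product

- all flasks from highest to lowest amount of links, in percent of the first end groups charged, at 1.0 h (noon / spring / summer / midnight / winter)
- the same order at 3.0 min (noon / spring / summer / midnight / winter)
- the amount of links, in percent of the first end groups charged of the flask you put first, at 1.0 h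
- the amount of links, in percent of the first end groups charged of the flask you put last, at 1.0 h

The blue run shows links falling late, from 64.8 % at 20.0 min to 56.0 % at 40.0 min. Each link made one by-product, and one side product, counted as two, keeps one by-product, so in blue by-product stands at 77.6 % of the charge, then 74.0 %.

With second end groups taken at 12 mM, the quotient [links][by-product]/([first end groups][second end groups]) reads 48.6, then 48.1. The exchange therefore behaves as a pre-equilibrium, and [first end groups] follows [links][by-product].

Links are lost by reaction with first end groups, at a rate proportional to [first end groups][links]. Taking by-product per charge as nearly constant, the fraction of links left, l, then loses at a rate proportional to l squared and to the charge squared. So 1/l climbs in a straight line with time. In blue it climbs by 0.0121 min⁻¹, the drain slope, from a value of 1.30 at zero time.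

Scaled by the charge squared, midnight's slope is 0.00641 min⁻¹. With the same zero-time value, this separate reckoning gives midnight 59.3 % at 1.0 h, and smaller charges stand higher. It is not applied to noon: grey, at 40.0 min, still holds 32.5 % of first end groups beside 2.7 % of links.

The forecast gives midnight > spring > summer > winter > noon at 1.0 h and midnight > spring > summer > winter > noon at 3.0 min, with 56.5 % (52 % to 61 %) for midnight and 4.7 % (3.2 % to 6.8 %) for noon. Its grounds: “the exchange is equilibrated and links slowly drain into side product”. The reckoning above stands higher for midnight.

The flasks give midnight > spring > summer > winter > noon at 1.0 h and midnight > spring > summer > winter > noon at 3.0 min, with midnight at 60.8 % and noon at 4.74 %.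

first end groups + second end groups ⇌ links + by-product (K = 47.4, k = 41.7 M⁻¹ min⁻¹); gas ⇌ second end groups, rate k2*(csat - [second end groups]) (kL = 1.32 min⁻¹); first end groups + links → side product (k = 0.484 M⁻¹ min⁻¹) For midnight left until 4.0 h, the drain slope carried on from 60.8 % lifts the reciprocal by 1.15, which reckons links at 35.7 %. That flask holds 35.2 % of links beside 61.6 % of side product.

The readings were computed from invented constants; noise was put on by code.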